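We begin with the small charge, blue, and ask what a given amount of E does to the rate.

| setting | violet | blue | amber | green |
|---|---|---|---|---|
| Z | 0.500 M | 0.200 M | 1.00 M | 0.500 M |
| E |  |  |  | 0.150 M |
| time |  |  |  | 38 h |

| run | time / h | [E] / M |
|---|---|---|
| violet run | 1.5 | 0.031 |
| violet run | 2.4 | 0.026 |
| violet run | 3.8 | 0.061 |
| violet run | 6.0 | 0.094 |
| violet run | 9.6 | 0.132 |
| violet run | 15 | 0.146 |
| violet run | 24 | 0.203 |
| violet run | 38 | 0.223 |
| blue run | 1.5 | 0.004 |
| blue run | 2.4 | 0.018 |
| blue run | 3.8 | 0.020 |
| blue run | 6.0 | 0.017 |
| blue run | 9.6 | 0.028 |
| blue run | 15 | 0.037 |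
| blue run | 24 | 0.052 |
| blue run | 38 | 0.068 |
| amber run | 1.5 | 0.085 |
| amber run | 2.4 | 0.132 |
| amber run | 3.8 | 0.190 |
| amber run | 6.0 | 0.253 |
| amber run | 9.6 | 0.323 |
| amber run | 15 | 0.403 |
| amber run | 24 | 0.463 |
| amber run | 38 | 0.506 |

(readings scatter by 0.005 M)

- Overall: Z -> E.
- Constant volume, constant temperature.
- A reading of a species includes what of it is bound.
- An order is taken over about fifteen percent of the charge, up and down.
- A share of E counts the E that was charged too.

1. order of the initial rate in [Z], near the charge of the violet run, the rate being that where two percent of its Z are E (one fixed amount of E, the same in the runs compared)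
2. E in the green run at 38 h, as a share of the Z charged

Blue's mean rate falls from 0.00526 M/h over its opening to 0.00114 M/h once its E stands near 0.052 M to 0.068 M. Violet, with about that much E, still runs at 0.0150 M/h against 0.0161 M/h over its opening. About the same E thus goes with a large fall in blue and a slight one in violet, so we take the effect of E on the rate in green as a small correction to violet, which has the same Z.

We carry the made share: the E formed from Z by 38 h in a charge of 0.500 M, as a share of that charge. Violet reads:

made = 0.223 M / 0.500 M = 44.6%

Violet, blue and amber each read slower late than early, so we grant E no speeding. Adding one scatter to violet's reading gives the upper bound: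

top = (0.150 M + 0.223 M + 0.005 M) / 0.500 M = 75.6%

For the lower bound, suppose reversal is the brake and green is near its balance. Amber holds 0.506 M of E in 1.00 M and is still climbing, so green's balance lies above that fraction of its total 0.650 M:

low = 65.8%

We commit to charged E as a passenger:

share = 30.0% + 44.6% = 74.6%

The forecast gave an order of 1.8 and 60% for green, and of the late slowing it said “It looks like reversal or inhibition”; its share for green is lower than our bound.

The flask gives an order of 1.8 and 75.5% for green, 0.90 percentage points above our share, less than the 1 point that one scatter is worth.

    2 Z ⇌ Z2, settled at all times (0.2260 /M)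
    Z2 → E + Z (0.5220 /h)
    2 Z → Xi (0.03924 /M/h)

No step here has E among its reactants, so the charged E adds to the made share unchanged. Green stays at 75.5% because of the step joining two Z into Xi. The same green run without that step gives 94.3%, which is 19 points more. Taking off the charged E, that run has a made share of 64.3%.

(All runs stem from a simulated flask from invented constants; noise was put on by code.)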